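**Retrosynthetic overview**
1. The 20-membered lactone (ring C) is closed last at C8=C9 by Z-selective ring-closing metathesis; C10–C11 and the C11 carbinol are made just before by chiral-phosphoric-acid allylboration of a Z-enal.
2. The C1–O19 ester joins a West hydroxy-enal (C11–C24) to an East acid (C1–C8, C5 as silyl ether); the C5 ketone is unveiled only after the ester exists, and no base is used afterwards.
3. The East acid comes from a dihydropyranone built by a new carbene-catalysed [4+2] that sets C4 and locks the 2Z alkene.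
4. West: side chain by Nozaki–Hiyama–Kishi addition of an epoxy vinyl iodide to a C19 aldehyde; C18 by hydroboration of an isopropenyl group; oxolane ring A by 5-endo opening of an organocatalytically made C14–C15 epoxide; C12=C13 by Still–Gennari olefination; C17 by catalytic allylboration of methacrolein.
5. Ring order: C14–C15 oxirane (step 3) → oxolane ring A (step 5); side-chain oxirane ring B (step 9); temporary dihydropyranone (step 16, opened in step 17); macrolactone ring C (step 22).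

Assumption: the target is exactly the given SMILES, i.e. (2Z,4S,6E,8Z,11R,12Z,14R,15S,17R,18R,19R,20E,22R,23R) in macrolide numbering (C1 = lactone carbonyl, C24 = epoxide methyl); this numbering is used for locants in the text. The route is a proposal and has not been run.

**Step 1**
Reactants: 1 methacrolein; 2 allylboronic acid pinacol ester
Product: 3 (3R)-2-methylhexa-1,5-dien-3-ol
Conditions: (R)-TRIP [(R)-3,3′-bis(2,4,6-triisopropylphenyl)-1,1′-binaphthalene-2,2′-diyl hydrogen phosphate] (5 mol%), 4 Å MS, toluene, −30 °C; aqueous work-up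
Reagents that add atoms: none
Why: Chiral-phosphoric-acid-catalysed allylboration (Antilla type), in which the acid bridges the boronate oxygen and the formyl C–H in a chair transition state so that allyl adds to one enal face, setting C17 (R) as the first stereocentre from two achiral partners.

**Step 2**
Reactants: 3 (3R)-2-methylhexa-1,5-dien-3-ol; 4 (E)-but-2-enal
Product: 5 (2E,5R)-5-hydroxy-6-methylhepta-2,6-dienal
Conditions: 4 (5 equiv), second-generation Hoveyda–Grubbs catalyst (3 mol%), CH2Cl2, 40 °C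
Reagents that add atoms: none
Why: Olefin cross-metathesis, in which only the monosubstituted alkene reacts (the 1,1-disubstituted alkene is inert) and the enal partner gives the E-alkene with loss of propene.

**Step 3**
Reactants: 5 (2E,5R)-5-hydroxy-6-methylhepta-2,6-dienal
Product: 6 (2R,3S)-3-[(2R)-2-hydroxy-3-methylbut-3-en-1-yl]oxirane-2-carbaldehyde
Conditions: (R)-2-[bis(3,5-bis(trifluoromethyl)phenyl)(trimethylsilyloxy)methyl]pyrrolidine (10 mol%), 35% aq H2O2 (1.3 equiv), CH2Cl2, rt; crude used at once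
Reagents that add atoms: hydrogen peroxide, OO
Why: Jørgensen iminium/enamine epoxidation, in which hydroperoxide adds to the β-carbon on the face left open by the diarylsilyloxymethyl group and the enamine closes the ring, giving the trans (2R,3S) epoxide (C14, C15) under catalyst control; material from the minor enantiomer of 3 becomes a separable diastereomer.

**Step 4**
Reactants: 6 (2R,3S)-3-[(2R)-2-hydroxy-3-methylbut-3-en-1-yl]oxirane-2-carbaldehyde; 7 ethyl 2-[bis(2,2,2-trifluoroethoxy)phosphoryl]propanoate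
Product: 8 ethyl (2Z)-3-{(2S,3S)-3-[(2R)-2-hydroxy-3-methylbut-3-en-1-yl]oxiran-2-yl}-2-methylprop-2-enoate
Conditions: 7 (1.3 equiv), KN(SiMe3)2, 18-crown-6, THF, −78 °C
Reagents that add atoms: none
Why: Still–Gennari olefination, whose electron-poor phosphonate eliminates under kinetic control to the Z-trisubstituted enoate (C12=C13, C14 cis to C11).

**Step 5**
Reactants: 8 ethyl (2Z)-3-{(2S,3S)-3-[(2R)-2-hydroxy-3-methylbut-3-en-1-yl]oxiran-2-yl}-2-methylprop-2-enoate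
Product: 9 ethyl (2Z)-3-[(2R,3S,5R)-3-hydroxy-5-(prop-1-en-2-yl)oxolan-2-yl]-2-methylprop-2-enoate
Conditions: camphorsulfonic acid (10 mol%), CH2Cl2, 0 °C → rt
Reagents that add atoms: none
Why: Acid-catalysed 5-endo epoxide opening, in which the C17 hydroxyl attacks the allylic carbon C14 with inversion (the only alternative is a 4-exo oxetane), giving the 2,5-cis oxolane with the C15 hydroxyl trans to the side arm, a geometry that also prevents lactonisation onto the Z-ester.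

**Step 6**
Reactants: 9 ethyl (2Z)-3-[(2R,3S,5R)-3-hydroxy-5-(prop-1-en-2-yl)oxolan-2-yl]-2-methylprop-2-enoate
Product: 10 ethyl (2Z)-3-[(2R,3S,5R)-3-methoxy-5-(prop-1-en-2-yl)oxolan-2-yl]-2-methylprop-2-enoate
Conditions: Me3OBF4, 1,8-bis(dimethylamino)naphthalene, 4 Å MS, CH2Cl2, rt
Reagents that add atoms: trimethyloxonium tetrafluoroborate, C[O+](C)C.F[B-](F)(F)F
Why: O-methylation with Meerwein salt under a non-nucleophilic proton scavenger, which leaves the enoate and the alkene untouched.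

**Step 7**
Reactants: 10 ethyl (2Z)-3-[(2R,3S,5R)-3-methoxy-5-(prop-1-en-2-yl)oxolan-2-yl]-2-methylprop-2-enoate
Product: 12 ethyl (2Z)-3-{(2R,3S,5R)-5-[(2S)-1-hydroxypropan-2-yl]-3-methoxyoxolan-2-yl}-2-methylprop-2-enoate, via B-alkyl-9-BBN adduct 11 (not isolated)
Conditions: 9-BBN, THF, 0 °C → rt; then NaBO3·4H2O, H2O, rt
Reagents that add atoms: 9-borabicyclo[3.3.1]nonane, B1C2CCCC1CCC2; sodium perborate tetrahydrate, [Na+].[O-]OB=O.O.O.O.O
Why: Hydroboration–oxidation under substrate control (Still–Barrish/Kishi model: allylic C17–H eclipses the alkene and the borane adds anti to the ring carbon), giving the anti C17–O/C18–Me isomer; 9-BBN spares the conjugated ester.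

**Step 8**
Reactants: 12 ethyl (2Z)-3-{(2R,3S,5R)-5-[(2S)-1-hydroxypropan-2-yl]-3-methoxyoxolan-2-yl}-2-methylprop-2-enoate
Product: 13 ethyl (2Z)-3-{(2R,3S,5R)-3-methoxy-5-[(2R)-1-oxopropan-2-yl]oxolan-2-yl}-2-methylprop-2-enoate
Conditions: Dess–Martin periodinane, NaHCO3, CH2Cl2, 0 °C; used crude
Reagents that add atoms: none
Why: Dess–Martin oxidation, mild and buffered so that the α-stereocentre C18 of the aldehyde is not epimerised.

**Step 9**
Reactants: 4 (E)-but-2-enal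
Product: 14 (2S,3R)-3-methyloxirane-2-carbaldehyde
Conditions: (S)-2-[bis(3,5-bis(trifluoromethyl)phenyl)(trimethylsilyloxy)methyl]pyrrolidine (10 mol%), 35% aq H2O2, CH2Cl2, rt; dried solution used directly
Reagents that add atoms: hydrogen peroxide, OO
Why: The same Jørgensen epoxidation with the enantiomeric catalyst sets both side-chain epoxide centres (C22, C23) from an achiral enal.

**Step 10**
Reactants: 14 (2S,3R)-3-methyloxirane-2-carbaldehyde
Product: 15 (2R,3R)-2-[(E)-2-iodoethenyl]-3-methyloxirane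
Conditions: CrCl2 (6 equiv), CHI3 (2 equiv), THF, 0 °C
Reagents that add atoms: iodoform, IC(I)I
Why: Takai olefination, which gives the E-vinyl iodide through a gem-dichromium species and tolerates the epoxide.

**Step 11**
Reactants: 13 ethyl (2Z)-3-{(2R,3S,5R)-3-methoxy-5-[(2R)-1-oxopropan-2-yl]oxolan-2-yl}-2-methylprop-2-enoate; 15 (2R,3R)-2-[(E)-2-iodoethenyl]-3-methyloxirane
Product: 16 ethyl (2Z)-3-{(2R,3S,5R)-5-[(2S,3R,4E)-3-hydroxy-5-[(2R,3R)-3-methyloxiran-2-yl]pent-4-en-2-yl]-3-methoxyoxolan-2-yl}-2-methylprop-2-enoate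
Conditions: 15 (1.5 equiv), CrCl2 (4 equiv), NiCl2 (1 mol%), DMSO, rt; minor C19 epimer removed by chromatography
Reagents that add atoms: none
Why: Nozaki–Hiyama–Kishi coupling, in which the alkenyl trivalent chromium species adds to the aldehyde in the Felkin–Anh sense (syn to C18–Me) reinforced by 1,3-anti induction from the ring oxygen, setting C19 (R) with the E-alkene retained.

**Step 12**
Reactants: 16 ethyl (2Z)-3-{(2R,3S,5R)-5-[(2S,3R,4E)-3-hydroxy-5-[(2R,3R)-3-methyloxiran-2-yl]pent-4-en-2-yl]-3-methoxyoxolan-2-yl}-2-methylprop-2-enoate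
Product: 17 (2S,3R,4E)-2-{(2R,4S,5R)-5-[(1Z)-3-hydroxy-2-methylprop-1-en-1-yl]-4-methoxyoxolan-2-yl}-5-[(2R,3R)-3-methyloxiran-2-yl]pent-4-en-3-ol
Conditions: i-Bu2AlH (3.5 equiv), CH2Cl2, −78 °C; aqueous work-up
Reagents that add atoms: none
Why: 1,2-Reduction of the enoate by i-Bu2AlH at low temperature gives the Z-allylic alcohol without touching the epoxide.

**Step 13**
Reactants: 17 (2S,3R,4E)-2-{(2R,4S,5R)-5-[(1Z)-3-hydroxy-2-methylprop-1-en-1-yl]-4-methoxyoxolan-2-yl}-5-[(2R,3R)-3-methyloxiran-2-yl]pent-4-en-3-ol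
Product: 18 (2Z)-3-{(2R,3S,5R)-5-[(2S,3R,4E)-3-hydroxy-5-[(2R,3R)-3-methyloxiran-2-yl]pent-4-en-2-yl]-3-methoxyoxolan-2-yl}-2-methylprop-2-enal
Conditions: TEMPO (10 mol%), PhI(OAc)2 (1.1 equiv), CH2Cl2, rt
Reagents that add atoms: none
Why: Oxoammonium (TEMPO/PhI(OAc)2) oxidation, selective for the primary allylic alcohol over the hindered secondary C19 alcohol and mild enough to keep the Z-enal.

**Step 14**
Reactants: 19 acrolein; 20 2-(triphenyl-λ5-phosphanylidene)propanal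
Product: 21 (2E)-2-methylpenta-2,4-dienal
Conditions: 19 (3 equiv), CH2Cl2, rt
Reagents that add atoms: none
Why: Wittig olefination with a stabilised ylide gives the E-trisubstituted dienal (future C5–C8).

**Step 15**
Reactants: 22 (2E)-2-methylpent-2-enoic acid
Product: 23 (2E)-2-methylpent-2-enoyl chloride
Conditions: (COCl)2, DMF (cat.), CH2Cl2, 0 °C → rt
Reagents that add atoms: oxalyl chloride, ClC(=O)C(=O)Cl
Why: Standard acid chloride formation through the Vilsmeier intermediate.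

**Step 16**
Reactants: 23 (2E)-2-methylpent-2-enoyl chloride; 21 (2E)-2-methylpenta-2,4-dienal
Product: 24 (5S,6S)-3,5-dimethyl-6-[(2E)-penta-2,4-dien-2-yl]-5,6-dihydro-2H-pyran-2-one
Conditions: (5aS,10bR)-2-mesityl-5a,10b-dihydro-4H,6H-indeno[2,1-b][1,2,4]triazolo[4,3-d][1,4]oxazin-2-ium chloride (10 mol%; enantiomer to be confirmed by screening), i-Pr2NEt (2.2 equiv), 4 Å MS, toluene, −20 °C → rt
Reagents that add atoms: none
Why: Proposed new method: carbene-catalysed formal [4+2] (vinylogous aldol–lactonisation), in which the acid chloride acylates the carbene, the amine removes the γ-proton to give an s-cis azolium dienolate, its γ-carbon adds to the aldehyde C=O inside the chiral pocket (setting C4 as S) and the alkoxide expels the carbene to close the lactone, locking C2=C3 as Z; the closest known reaction type is the carbene-catalysed [4+2] annulation of azolium dienolates with trifluoromethyl ketones or isatins, here extended to an unactivated α-branched enal and a γ-substituted dienolate (the C5 configuration is irrelevant, as C5 becomes a ketone).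

**Step 17**
Reactants: 24 (5S,6S)-3,5-dimethyl-6-[(2E)-penta-2,4-dien-2-yl]-5,6-dihydro-2H-pyran-2-one
Product: 27 (2Z,4S,5S,6E)-2,4,6-trimethyl-5-(triethylsilyloxy)nona-2,6,8-trienoic acid, via lithium hydroxy-carboxylate 25 (not isolated), via bis-triethylsilyl derivative 26 (not isolated)
Conditions: LiOH, THF/H2O, 0 °C; evaporate; TESCl, imidazole, DMF, 0 °C; pH 5 aqueous work-up
Reagents that add atoms: lithium hydroxide, [Li+].[OH-]; chlorotriethylsilane, CC[Si](Cl)(CC)CC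
Why: Saponification of the lactone, silylation of the carboxylate salt before it can relactonise, and hydrolysis of the labile silyl ester on work-up give the Z-acid with C5 masked.

**Step 18**
Reactants: 18 (2Z)-3-{(2R,3S,5R)-5-[(2S,3R,4E)-3-hydroxy-5-[(2R,3R)-3-methyloxiran-2-yl]pent-4-en-2-yl]-3-methoxyoxolan-2-yl}-2-methylprop-2-enal; 27 (2Z,4S,5S,6E)-2,4,6-trimethyl-5-(triethylsilyloxy)nona-2,6,8-trienoic acid
Product: 28 (2R,3R,4E)-2-{(2R,4S,5R)-4-methoxy-5-[(1Z)-2-methyl-3-oxoprop-1-en-1-yl]oxolan-2-yl}-5-[(2R,3R)-3-methyloxiran-2-yl]pent-4-en-3-yl (2Z,4S,5S,6E)-2,4,6-trimethyl-5-(triethylsilyloxy)nona-2,6,8-trienoate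
Conditions: 27, 2,4,6-trichlorobenzoyl chloride, Et3N, toluene, rt; then 18, DMAP, toluene, rt
Reagents that add atoms: none
Why: Yamaguchi esterification acylates the C19 alcohol with retention; with C5 still a silyl ether, C4–H is not acidic, so neither C4 nor the Z-alkene is scrambled.

**Step 19**
Reactants: 28 (the triethylsilyl ether ester above)
Product: 29 (2R,3R,4E)-2-{(2R,4S,5R)-4-methoxy-5-[(1Z)-2-methyl-3-oxoprop-1-en-1-yl]oxolan-2-yl}-5-[(2R,3R)-3-methyloxiran-2-yl]pent-4-en-3-yl (2Z,4S,5S,6E)-5-hydroxy-2,4,6-trimethylnona-2,6,8-trienoate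
Conditions: HF·pyridine, pyridine, THF, 0 °C; used at once
Reagents that add atoms: none
Why: Buffered fluoride desilylation frees the C5 alcohol; immediate use forestalls translactonisation onto the Z-ester.

**Step 20**
Reactants: 29 (the C5 alcohol above)
Product: 30 (2R,3R,4E)-2-{(2R,4S,5R)-4-methoxy-5-[(1Z)-2-methyl-3-oxoprop-1-en-1-yl]oxolan-2-yl}-5-[(2R,3R)-3-methyloxiran-2-yl]pent-4-en-3-yl (2Z,4S,6E)-2,4,6-trimethyl-5-oxonona-2,6,8-trienoate
Conditions: Dess–Martin periodinane, NaHCO3 (solid), CH2Cl2, 0 °C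
Reagents that add atoms: none
Why: Dess–Martin oxidation gives the dienone under near-neutral conditions; from here no base is used because C4–H is now vinylogously acidic.

**Step 21**
Reactants: 30 (the keto enal above); 2 allylboronic acid pinacol ester
Product: 31 (2R,3R,4E)-2-{(2R,4S,5R)-5-[(1Z,3R)-3-hydroxy-2-methylhexa-1,5-dien-1-yl]-4-methoxyoxolan-2-yl}-5-[(2R,3R)-3-methyloxiran-2-yl]pent-4-en-3-yl (2Z,4S,6E)-2,4,6-trimethyl-5-oxonona-2,6,8-trienoate
Conditions: 2 (1.5 equiv), (R)-TRIP (10 mol%), 4 Å MS, toluene, −30 °C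
Reagents that add atoms: none
Why: Chiral-phosphoric-acid-catalysed allylboration again, aldehyde-selective (ketone and esters inert) and acidic rather than basic, with catalyst control setting C11 (R) as in step 1.

**Step 22**
Reactants: 31 (the homoallylic alcohol above)
Product: 32 CNP0117824.1
Conditions: Grubbs Z-selective cyclometalated ruthenium nitrate catalyst [Ru(κ2-NO3)(C,C-chelating N-adamantyl-N′-(2,6-diisopropylphenyl)imidazolinylidene)(=CH-C6H4-2-O-i-Pr)] (10 mol%), 1,2-dichloroethane (1 mM), 45 °C, static vacuum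
Reagents that add atoms: none
Why: Z-selective ring-closing olefin metathesis, in which the catalyst engages only the two terminal alkenes (E-internal and trisubstituted alkenes are inert) and its side-bound metallacycle delivers the cis C8=C9 bond of the E,Z-dienone with loss of ethene under neutral conditions.

**Compound list**
1 | methacrolein (2-methylprop-2-enal) | CC(=C)C=O | starting material
2 | allylboronic acid pinacol ester | C=CCB1OC(C)(C)C(C)(C)O1 | starting material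
3 | (3R)-2-methylhexa-1,5-dien-3-ol | C=CC[C@H](C(C)=C)O | intermediate
4 | (E)-but-2-enal (crotonaldehyde) | C/C=C/C=O | starting material
5 | (2E,5R)-5-hydroxy-6-methylhepta-2,6-dienal | O=C/C=C/C[C@H](C(C)=C)O | intermediate
6 | (2R,3S)-3-[(2R)-2-hydroxy-3-methylbut-3-en-1-yl]oxirane-2-carbaldehyde | O[C@@H](C(C)=C)C[C@@H]1O[C@H]1C=O | intermediate
7 | ethyl 2-[bis(2,2,2-trifluoroethoxy)phosphoryl]propanoate | CCOC(=O)C(C)P(=O)(OCC(F)(F)F)OCC(F)(F)F | starting material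
8 | ethyl (2Z)-3-{(2S,3S)-3-[(2R)-2-hydroxy-3-methylbut-3-en-1-yl]oxiran-2-yl}-2-methylprop-2-enoate | O[C@@H](C(C)=C)C[C@@H]1O[C@H]1/C=C(/C)C(=O)OCC | intermediate
9 | ethyl (2Z)-3-[(2R,3S,5R)-3-hydroxy-5-(prop-1-en-2-yl)oxolan-2-yl]-2-methylprop-2-enoate | O[C@H]1C[C@H](C(C)=C)O[C@@H]1/C=C(/C)C(=O)OCC | intermediate
10 | ethyl (2Z)-3-[(2R,3S,5R)-3-methoxy-5-(prop-1-en-2-yl)oxolan-2-yl]-2-methylprop-2-enoate | CO[C@H]1C[C@H](C(C)=C)O[C@@H]1/C=C(/C)C(=O)OCC | intermediate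
11 | ethyl (2Z)-3-{(2R,3S,5R)-5-[(2S)-1-(9-borabicyclo[3.3.1]nonan-9-yl)propan-2-yl]-3-methoxyoxolan-2-yl}-2-methylprop-2-enoate | CO[C@H]1C[C@H]([C@@H](C)CB2C3CCCC2CCC3)O[C@@H]1/C=C(/C)C(=O)OCC | intermediate
12 | ethyl (2Z)-3-{(2R,3S,5R)-5-[(2S)-1-hydroxypropan-2-yl]-3-methoxyoxolan-2-yl}-2-methylprop-2-enoate | CO[C@H]1C[C@H]([C@@H](C)CO)O[C@@H]1/C=C(/C)C(=O)OCC | intermediate
13 | ethyl (2Z)-3-{(2R,3S,5R)-3-methoxy-5-[(2R)-1-oxopropan-2-yl]oxolan-2-yl}-2-methylprop-2-enoate | CO[C@H]1C[C@H]([C@@H](C)C=O)O[C@@H]1/C=C(/C)C(=O)OCC | intermediate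
14 | (2S,3R)-3-methyloxirane-2-carbaldehyde | O=C[C@H]1O[C@@H]1C | intermediate
15 | (2R,3R)-2-[(E)-2-iodoethenyl]-3-methyloxirane | I/C=C/[C@H]1O[C@@H]1C | intermediate
16 | ethyl (2Z)-3-{(2R,3S,5R)-5-[(2S,3R,4E)-3-hydroxy-5-[(2R,3R)-3-methyloxiran-2-yl]pent-4-en-2-yl]-3-methoxyoxolan-2-yl}-2-methylprop-2-enoate | CO[C@H]1C[C@H]([C@@H](C)[C@H](O)/C=C/[C@H]2O[C@@H]2C)O[C@@H]1/C=C(/C)C(=O)OCC | intermediate
17 | (2S,3R,4E)-2-{(2R,4S,5R)-5-[(1Z)-3-hydroxy-2-methylprop-1-en-1-yl]-4-methoxyoxolan-2-yl}-5-[(2R,3R)-3-methyloxiran-2-yl]pent-4-en-3-ol | CO[C@H]1C[C@H]([C@@H](C)[C@H](O)/C=C/[C@H]2O[C@@H]2C)O[C@@H]1/C=C(/C)CO | intermediate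
18 | (2Z)-3-{(2R,3S,5R)-5-[(2S,3R,4E)-3-hydroxy-5-[(2R,3R)-3-methyloxiran-2-yl]pent-4-en-2-yl]-3-methoxyoxolan-2-yl}-2-methylprop-2-enal | CO[C@H]1C[C@H]([C@@H](C)[C@H](O)/C=C/[C@H]2O[C@@H]2C)O[C@@H]1/C=C(/C)C=O | intermediate
19 | acrolein (prop-2-enal) | C=CC=O | starting material
20 | 2-(triphenyl-λ5-phosphanylidene)propanal | CC(C=O)=P(c1ccccc1)(c1ccccc1)c1ccccc1 | starting material
21 | (2E)-2-methylpenta-2,4-dienal | O=C/C(C)=C/C=C | intermediate
22 | (2E)-2-methylpent-2-enoic acid | CC/C=C(\C)C(=O)O | starting material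
23 | (2E)-2-methylpent-2-enoyl chloride | CC/C=C(\C)C(=O)Cl | intermediate
24 | (5S,6S)-3,5-dimethyl-6-[(2E)-penta-2,4-dien-2-yl]-5,6-dihydro-2H-pyran-2-one | O=C1O[C@H](/C(C)=C/C=C)[C@@H](C)C=C1C | intermediate
25 | lithium (2Z,4S,5S,6E)-5-hydroxy-2,4,6-trimethylnona-2,6,8-trienoate | [Li+].[O-]C(=O)/C(C)=C\[C@H](C)[C@H](O)/C(C)=C/C=C | intermediate
26 | triethylsilyl (2Z,4S,5S,6E)-2,4,6-trimethyl-5-(triethylsilyloxy)nona-2,6,8-trienoate | CC[Si](CC)(CC)OC(=O)/C(C)=C\[C@H](C)[C@H](O[Si](CC)(CC)CC)/C(C)=C/C=C | intermediate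
27 | (2Z,4S,5S,6E)-2,4,6-trimethyl-5-(triethylsilyloxy)nona-2,6,8-trienoic acid | OC(=O)/C(C)=C\[C@H](C)[C@H](O[Si](CC)(CC)CC)/C(C)=C/C=C | intermediate
28 | (2R,3R,4E)-2-{(2R,4S,5R)-4-methoxy-5-[(1Z)-2-methyl-3-oxoprop-1-en-1-yl]oxolan-2-yl}-5-[(2R,3R)-3-methyloxiran-2-yl]pent-4-en-3-yl (2Z,4S,5S,6E)-2,4,6-trimethyl-5-(triethylsilyloxy)nona-2,6,8-trienoate | CO[C@H]1C[C@H]([C@@H](C)[C@H](OC(=O)/C(C)=C\[C@H](C)[C@H](O[Si](CC)(CC)CC)/C(C)=C/C=C)/C=C/[C@H]2O[C@@H]2C)O[C@@H]1/C=C(/C)C=O | intermediate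
29 | (2R,3R,4E)-2-{(2R,4S,5R)-4-methoxy-5-[(1Z)-2-methyl-3-oxoprop-1-en-1-yl]oxolan-2-yl}-5-[(2R,3R)-3-methyloxiran-2-yl]pent-4-en-3-yl (2Z,4S,5S,6E)-5-hydroxy-2,4,6-trimethylnona-2,6,8-trienoate | CO[C@H]1C[C@H]([C@@H](C)[C@H](OC(=O)/C(C)=C\[C@H](C)[C@H](O)/C(C)=C/C=C)/C=C/[C@H]2O[C@@H]2C)O[C@@H]1/C=C(/C)C=O | intermediate
30 | (2R,3R,4E)-2-{(2R,4S,5R)-4-methoxy-5-[(1Z)-2-methyl-3-oxoprop-1-en-1-yl]oxolan-2-yl}-5-[(2R,3R)-3-methyloxiran-2-yl]pent-4-en-3-yl (2Z,4S,6E)-2,4,6-trimethyl-5-oxonona-2,6,8-trienoate | CO[C@H]1C[C@H]([C@@H](C)[C@H](OC(=O)/C(C)=C\[C@H](C)C(=O)/C(C)=C/C=C)/C=C/[C@H]2O[C@@H]2C)O[C@@H]1/C=C(/C)C=O | intermediate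
31 | (2R,3R,4E)-2-{(2R,4S,5R)-5-[(1Z,3R)-3-hydroxy-2-methylhexa-1,5-dien-1-yl]-4-methoxyoxolan-2-yl}-5-[(2R,3R)-3-methyloxiran-2-yl]pent-4-en-3-yl (2Z,4S,6E)-2,4,6-trimethyl-5-oxonona-2,6,8-trienoate | CO[C@H]1C[C@H]([C@@H](C)[C@H](OC(=O)/C(C)=C\[C@H](C)C(=O)/C(C)=C/C=C)/C=C/[C@H]2O[C@@H]2C)O[C@@H]1/C=C(/C)[C@H](O)CC=C | intermediate
32 | CNP0117824.1, the (2Z,4S,6E,8Z,11R,12Z,14R,15S,17R,18R,19R,20E,22R,23R) macrolide | CO[C@H]1C[C@H]2O[C@@H]1/C=C(/C)[C@H](O)C/C=C\C=C(/C)C(=O)[C@@H](C)/C=C(/C)C(=O)O[C@H](/C=C/[C@H]1O[C@@H]1C)[C@@H]2C | target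

**Step count**
Total: 22 steps. Longest linear sequence: 16 steps (1–8, 11–13, 18–22).

**Three steps most likely to fail**

Step 16 (the proposed carbene-catalysed [4+2]). Risks are benzoin or Stetter reaction of the aldehyde with the free carbene, α- instead of γ-attack of the dienolate, and weak enantiocontrol at the remote γ-carbon. The fallback uses known chemistry and sets out from 21. A Denmark-type Lewis-base-catalysed anti-aldol (SiCl4, chiral bisphosphoramide, CH2Cl2, −78 °C) with the tert-butyldimethylsilyl ketene acetal of methyl propanoate gives methyl (2R,3S,4E)-3-hydroxy-2,4-dimethylhepta-4,6-dienoate F1. Silylation (TESCl, imidazole) gives methyl (2R,3S,4E)-2,4-dimethyl-3-(triethylsilyloxy)hepta-4,6-dienoate F2. i-Bu2AlH at −78 °C gives (2R,3S,4E)-2,4-dimethyl-3-(triethylsilyloxy)hepta-4,6-dienal F3. Still–Gennari olefination with 7 gives ethyl (2Z,4S,5S,6E)-2,4,6-trimethyl-5-(triethylsilyloxy)nona-2,6,8-trienoate F4, and LiOH hydrolysis brings the sequence back to the route at 27.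

Step 22 (Z-selective ring-closing metathesis onto an electron-poor dienone, in the presence of a free alcohol and a vinyl epoxide). The fallback moves ring closure ahead of the C5 oxidation and sets out from 28. Allylboration as in step 21 gives (2R,3R,4E)-2-{(2R,4S,5R)-5-[(1Z,3R)-3-hydroxy-2-methylhexa-1,5-dien-1-yl]-4-methoxyoxolan-2-yl}-5-[(2R,3R)-3-methyloxiran-2-yl]pent-4-en-3-yl (2Z,4S,5S,6E)-2,4,6-trimethyl-5-(triethylsilyloxy)nona-2,6,8-trienoate F5. Metathesis on this electron-rich silyloxydiene gives the macrolide 32 with C5 as a (5S)-triethylsilyloxy carbon F6. TBSCl/imidazole gives the 11-O-tert-butyldimethylsilyl ether of that macrolide F7. Selective cleavage of the triethylsilyl ether (HF·pyridine, pyridine, 0 °C) gives the 11-O-tert-butyldimethylsilyl (5S)-5-hydroxy macrolide F8. Dess–Martin oxidation gives the 11-O-tert-butyldimethylsilyl ether of 32 F9, and HF·pyridine removes the last silyl group under acidic conditions to come back to the route at 32.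

Step 11 (substrate-controlled C19 selectivity of the Nozaki–Hiyama–Kishi addition, and CrCl2 next to a vinyl epoxide). The fallback sets out from 16 obtained as an epimer mixture. Dess–Martin oxidation gives ethyl (2Z)-3-{(2R,3S,5R)-3-methoxy-5-[(2R,4E)-5-[(2R,3R)-3-methyloxiran-2-yl]-3-oxopent-4-en-2-yl]oxolan-2-yl}-2-methylprop-2-enoate F10. Catalyst-controlled Corey–Bakshi–Shibata reduction ((R)-2-methyl-CBS-oxazaborolidine, catecholborane, toluene, −78 °C) then returns the single 19R alcohol to the route at 16.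

**Further compounds**
F1 | step 16 | methyl (2R,3S,4E)-3-hydroxy-2,4-dimethylhepta-4,6-dienoate | COC(=O)[C@H](C)[C@H](O)/C(C)=C/C=C
F2 | step 16 | methyl (2R,3S,4E)-2,4-dimethyl-3-(triethylsilyloxy)hepta-4,6-dienoate | COC(=O)[C@H](C)[C@H](O[Si](CC)(CC)CC)/C(C)=C/C=C
F3 | step 16 | (2R,3S,4E)-2,4-dimethyl-3-(triethylsilyloxy)hepta-4,6-dienal | O=C[C@H](C)[C@H](O[Si](CC)(CC)CC)/C(C)=C/C=C
F4 | step 16 | ethyl (2Z,4S,5S,6E)-2,4,6-trimethyl-5-(triethylsilyloxy)nona-2,6,8-trienoate | CCOC(=O)/C(C)=C\[C@H](C)[C@H](O[Si](CC)(CC)CC)/C(C)=C/C=C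
F5 | step 22 | (2R,3R,4E)-2-{(2R,4S,5R)-5-[(1Z,3R)-3-hydroxy-2-methylhexa-1,5-dien-1-yl]-4-methoxyoxolan-2-yl}-5-[(2R,3R)-3-methyloxiran-2-yl]pent-4-en-3-yl (2Z,4S,5S,6E)-2,4,6-trimethyl-5-(triethylsilyloxy)nona-2,6,8-trienoate | CO[C@H]1C[C@H]([C@@H](C)[C@H](OC(=O)/C(C)=C\[C@H](C)[C@H](O[Si](CC)(CC)CC)/C(C)=C/C=C)/C=C/[C@H]2O[C@@H]2C)O[C@@H]1/C=C(/C)[C@H](O)CC=C
F6 | step 22 | macrolide 32 with the C5 ketone replaced by a (5S)-triethylsilyloxy carbon | CO[C@H]1C[C@H]2O[C@@H]1/C=C(/C)[C@H](O)C/C=C\C=C(/C)[C@@H](O[Si](CC)(CC)CC)[C@@H](C)/C=C(/C)C(=O)O[C@H](/C=C/[C@H]1O[C@@H]1C)[C@@H]2C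
F7 | step 22 | 11-O-tert-butyldimethylsilyl ether of F6 | CO[C@H]1C[C@H]2O[C@@H]1/C=C(/C)[C@H](O[Si](C)(C)C(C)(C)C)C/C=C\C=C(/C)[C@@H](O[Si](CC)(CC)CC)[C@@H](C)/C=C(/C)C(=O)O[C@H](/C=C/[C@H]1O[C@@H]1C)[C@@H]2C
F8 | step 22 | 11-O-tert-butyldimethylsilyl (5S)-5-hydroxy analogue of 32 | CO[C@H]1C[C@H]2O[C@@H]1/C=C(/C)[C@H](O[Si](C)(C)C(C)(C)C)C/C=C\C=C(/C)[C@@H](O)[C@@H](C)/C=C(/C)C(=O)O[C@H](/C=C/[C@H]1O[C@@H]1C)[C@@H]2C
F9 | step 22 | 11-O-tert-butyldimethylsilyl ether of 32 | CO[C@H]1C[C@H]2O[C@@H]1/C=C(/C)[C@H](O[Si](C)(C)C(C)(C)C)C/C=C\C=C(/C)C(=O)[C@@H](C)/C=C(/C)C(=O)O[C@H](/C=C/[C@H]1O[C@@H]1C)[C@@H]2C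
F10 | step 11 | ethyl (2Z)-3-{(2R,3S,5R)-3-methoxy-5-[(2R,4E)-5-[(2R,3R)-3-methyloxiran-2-yl]-3-oxopent-4-en-2-yl]oxolan-2-yl}-2-methylprop-2-enoate | CO[C@H]1C[C@H]([C@@H](C)C(=O)/C=C/[C@H]2O[C@@H]2C)O[C@@H]1/C=C(/C)C(=O)OCC
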